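**Plan**

- Retrosynthesis: the seco acid is traced back to its eight-membered lactone (ring A C1 acyl–O–CH2–C6'). Ring B is then cut at C1'–C6' and C4'–C5' with CO2 put back, which gives a 3-aryloxy-2-pyrone bearing a propargyl ester on ring A. Further cuts are the pyrone C3–O aryl ether bond, the ring A C1–CO2 bond and the benzylic C–C bond of the side chain.
- Enabling feature: ring B reads ether O (C1'), OH (C2'), H (C3'), CH3 (C4'), H (C5'), CH2OH (C6'). C1'–C4' are C3–C6 of triacetic acid lactone with every substituent in place. The C6' CH2OH can lactonise onto the ring A C1 carboxyl, so C5' and C6' can arrive as the alkyne of a propargyl ester.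
- Forward: ring A is bought as 4-hydroxy-2-methoxybenzaldehyde and elaborated (isobutyl addition, oxidation, asymmetric reduction, ortho-lithiation/CO2, propargyl ester). The pyrone is attached by rhodium carbenoid O–H insertion. Ring B and the lactone ring then form together in one thermal step; hydroxide opens the lactone and fluoride frees the carbinol.
- Stereochemistry: the single (S) benzylic carbinol comes from Corey–Bakshi–Shibata reduction of the aryl isobutyl ketone with the (R)-oxazaborolidine and is carried as a TBS ether.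

Key step: step 12

Remark: the O–H insertion product is written as its 4-hydroxy-2-pyrone tautomer, and adduct 18 carries no bridgehead descriptors because both of its diastereomers collapse to the same arene; ring A locants start at the carboxyl-bearing carbon (C1), ring B locants at the ether carbon (C1').

**Route**

Step 1
Reactants: 1 4-hydroxy-2-methoxybenzaldehyde
Product: 2 2-methoxy-4-(methoxymethoxy)benzaldehyde
Conditions: MeOCH2Cl, i-Pr2NEt, CH2Cl2, 0 °C → rt
Reagents that add atoms: chloromethyl methyl ether, COCCl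
Why: O-alkylation of the acidic para-formyl phenol (MOM ether formation) should be clean, and the acetal oxygen later serves as a directing group for ortho-lithiation.

Step 2
Reactants: 2 2-methoxy-4-(methoxymethoxy)benzaldehyde; 3 isobutylmagnesium bromide
Product: 4 rac-1-[2-methoxy-4-(methoxymethoxy)phenyl]-3-methylbutan-1-ol
Conditions: THF, 0 °C; then H2O (sat. aq. NH4Cl)
Reagents that add atoms: none
Why: Grignard 1,2-addition to the aryl aldehyde installs the whole side-chain skeleton, and the carbinol is left racemic because it is erased in step 3 and reset in step 4.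

Step 3
Reactants: 4 rac-1-[2-methoxy-4-(methoxymethoxy)phenyl]-3-methylbutan-1-ol
Product: 5 1-[2-methoxy-4-(methoxymethoxy)phenyl]-3-methylbutan-1-one
Conditions: MnO2 (activated, excess), CH2Cl2, rt
Reagents that add atoms: none
Why: Heterogeneous MnO2 oxidation is selective for the electron-rich benzylic alcohol, and its neutral conditions leave the MOM acetal intact.

Step 4
Reactants: 5 1-[2-methoxy-4-(methoxymethoxy)phenyl]-3-methylbutan-1-one
Product: 6 (1S)-1-[2-methoxy-4-(methoxymethoxy)phenyl]-3-methylbutan-1-ol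
Conditions: (R)-1-methyl-3,3-diphenyltetrahydro-1H,3H-pyrrolo[1,2-c][1,3,2]oxazaborole (10 mol %), BH3·SMe2, THF, –20 °C; then MeOH
Reagents that add atoms: none
Why: Corey–Bakshi–Shibata reduction, in which the (R)-oxazaborolidine–borane complex binds the ketone with the aryl group as the large substituent and delivers hydride to the Re face, should set the (S)-carbinol.

Step 5
Reactants: 6 (1S)-1-[2-methoxy-4-(methoxymethoxy)phenyl]-3-methylbutan-1-ol
Product: 7 tert-butyl{(1S)-1-[2-methoxy-4-(methoxymethoxy)phenyl]-3-methylbutoxy}dimethylsilane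
Conditions: t-BuMe2SiCl, imidazole, DMF, rt → 40 °C
Reagents that add atoms: tert-butyldimethylsilyl chloride, CC(C)(C)[Si](C)(C)Cl
Why: Standard silylation of a secondary alcohol gives a TBS ether that should withstand butyllithium, the rhodium carbenoid, heat and hydroxide and that is removed by fluoride without acid.

Step 6
Reactants: 7 tert-butyl{(1S)-1-[2-methoxy-4-(methoxymethoxy)phenyl]-3-methylbutoxy}dimethylsilane
Product: 9 3-[(1S)-1-(tert-butyldimethylsilyloxy)-3-methylbutyl]-2-methoxy-6-(methoxymethoxy)benzoic acid, via aryllithium 8 (not isolated)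
Conditions: n-BuLi, THF, –20 → 0 °C; CO2, –78 °C → rt; cold dil. HCl to pH 4
Reagents that add atoms: carbon dioxide, O=C=O
Why: Directed ortho-metalation should take place at the one C–H flanked by the methoxy and MOM-oxy groups, where both oxygens coordinate lithium and acidify the position, and carboxylation of the aryllithium then places the C1 carboxyl between them.

Step 7
Reactants: 9 3-[(1S)-1-(tert-butyldimethylsilyloxy)-3-methylbutyl]-2-methoxy-6-(methoxymethoxy)benzoic acid; 10 propargyl bromide
Product: 11 prop-2-yn-1-yl 3-[(1S)-1-(tert-butyldimethylsilyloxy)-3-methylbutyl]-2-methoxy-6-(methoxymethoxy)benzoate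
Conditions: K2CO3, DMF, rt
Reagents that add atoms: none
Why: SN2 alkylation of the carboxylate at oxygen is insensitive to the two ortho substituents that would block acyl substitution at this hindered acid.

Step 8
Reactants: 11 prop-2-yn-1-yl 3-[(1S)-1-(tert-butyldimethylsilyloxy)-3-methylbutyl]-2-methoxy-6-(methoxymethoxy)benzoate
Product: 13 prop-2-yn-1-yl 3-[(1S)-1-(tert-butyldimethylsilyloxy)-3-methylbutyl]-6-hydroxy-2-methoxybenzoate, via aryl trimethylsilyl ether 12 (not isolated)
Conditions: Me3SiOTf, 2,2'-bipyridyl, CH2Cl2, 0 °C → rt; then H2O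
Reagents that add atoms: none
Why: Silyl triflate–bipyridyl cleavage of an aromatic MOM ether runs through the aryl silyl ether, which hydrolyses on aqueous work-up, and the pyridine-buffered medium should spare the TBS ether, the ester and the alkyne where protic acid would ionise the benzylic position.

Step 9
Reactants: 14 triacetic acid lactone
Product: 15 3-diazo-6-methyl-2H-pyran-2,4(3H)-dione
Conditions: 4-acetamidobenzenesulfonyl azide, Et3N, MeCN, 0 °C → rt
Reagents that add atoms: 4-acetamidobenzenesulfonyl azide, CC(=O)Nc1ccc(cc1)S(=O)(=O)N=[N+]=[N-]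
Why: Regitz diazo transfer to the doubly activated C3 of a cyclic 1,3-dicarbonyl compound is the standard route to 2-diazo-1,3-diones.

Step 10
Reactants: 13 prop-2-yn-1-yl 3-[(1S)-1-(tert-butyldimethylsilyloxy)-3-methylbutyl]-6-hydroxy-2-methoxybenzoate; 15 3-diazo-6-methyl-2H-pyran-2,4(3H)-dione
Product: 16 prop-2-yn-1-yl 3-[(1S)-1-(tert-butyldimethylsilyloxy)-3-methylbutyl]-6-[(4-hydroxy-6-methyl-2-oxo-2H-pyran-3-yl)oxy]-2-methoxybenzoate
Conditions: Rh2(OAc)4 (2 mol %), PhF, 80 °C, slow addition of 15
Reagents that add atoms: none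
Why: Rhodium carbenoid O–H insertion (oxonium ylide, then proton transfer) followed by enolisation gives the 3-aryloxy-4-hydroxy-2-pyrone, and insertion into the phenol O–H is expected to outrun addition of this acceptor-substituted carbenoid to the electron-poor propargylic alkyne or to the arene.

Step 11
Reactants: 16 prop-2-yn-1-yl 3-[(1S)-1-(tert-butyldimethylsilyloxy)-3-methylbutyl]-6-[(4-hydroxy-6-methyl-2-oxo-2H-pyran-3-yl)oxy]-2-methoxybenzoate
Product: 17 prop-2-yn-1-yl 3-[(1S)-1-(tert-butyldimethylsilyloxy)-3-methylbutyl]-2-methoxy-6-{[6-methyl-2-oxo-4-(pivaloyloxy)-2H-pyran-3-yl]oxy}benzoate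
Conditions: t-BuCOCl, Et3N, CH2Cl2, 0 °C
Reagents that add atoms: pivaloyl chloride, CC(C)(C)C(Cl)=O
Why: O-acylation of the acidic 4-hydroxy-2-pyrone (a vinylogous carboxylic acid with C3 blocked) gives a heat-stable enol pivalate that the lactone-opening hydroxide later removes, whereas a benzyl ether would call for hydrogenolysis that also cuts the benzylic CH2–O bond of the lactone.

Step 12
Reactants: 17 prop-2-yn-1-yl 3-[(1S)-1-(tert-butyldimethylsilyloxy)-3-methylbutyl]-2-methoxy-6-{[6-methyl-2-oxo-4-(pivaloyloxy)-2H-pyran-3-yl]oxy}benzoate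
Product: 19 (S)-3-[1-(tert-butyldimethylsilyloxy)-3-methylbutyl]-4-methoxy-9-methyl-5-oxo-5H,7H-dibenzo[b,g][1,5]dioxocin-11-yl pivalate, via bicyclic lactone adduct 18 (not isolated)
Conditions: 1,2-dichlorobenzene (0.005 M, degassed), 2,6-di-tert-butyl-4-methylphenol (cat.), 190 °C, sealed tube
Reagents that add atoms: none
Why: Proposed new method: on heating, the tethered terminal alkyne should add across pyrone C3 and C6 of 17 in an intramolecular (4+2) cycloaddition to give the bridged 2-oxabicyclo[2.2.2]octadienone 18, which loses CO2 in an irreversible retro-(4+2) step and so delivers the benzene ring directly at the right oxidation level. The closest known reaction type is the thermal intramolecular 2-pyrone–alkyne Diels–Alder/decarboxylation through tethers that close five- or six-membered rings; a tether that closes an eight-membered ring lies outside that precedent. Ring B closes by the cycloaddition–cycloreversion pair (bonds C1'–C6' and C4'–C5'), and the eight-membered lactone closes as the fused tether ring of a type 1 intramolecular Diels–Alder reaction, helped by the ortho-phenylene unit and the planar ester, which leave few freely rotating bonds. No stereocentre is created in 19, because the two bridgehead centres of 18 vanish on aromatisation, and the silyl-protected (S)-carbinol is a spectator under neutral thermal conditions. The step needs regioselectivity (the alkyne carbon bearing CH2O to pyrone C3, the terminal CH to C6), and the tether secures it because the opposite orientation would have to span a meta-bridged nine-membered cyclophane; high dilution guards against intermolecular cycloaddition.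

Step 13
Reactants: 19 (S)-3-[1-(tert-butyldimethylsilyloxy)-3-methylbutyl]-4-methoxy-9-methyl-5-oxo-5H,7H-dibenzo[b,g][1,5]dioxocin-11-yl pivalate
Product: 20 3-[(1S)-1-(tert-butyldimethylsilyloxy)-3-methylbutyl]-6-[2-hydroxy-6-(hydroxymethyl)-4-methylphenoxy]-2-methoxybenzoic acid
Conditions: LiOH, THF/H2O, 50 °C; cold dil. HCl to pH 4
Reagents that add atoms: lithium hydroxide, [Li+].[OH-]
Why: Saponification cleaves the aryl pivalate and opens the eight-membered benzoate lactone to the carboxylate and the C6' hydroxymethyl group while the TBS ether is stable to hydroxide, and methanol is left out so that no hindered methyl ester can form.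

Step 14
Reactants: 20 3-[(1S)-1-(tert-butyldimethylsilyloxy)-3-methylbutyl]-6-[2-hydroxy-6-(hydroxymethyl)-4-methylphenoxy]-2-methoxybenzoic acid
Product: 21 3-[(1S)-1-hydroxy-3-methylbutyl]-6-[2-hydroxy-6-(hydroxymethyl)-4-methylphenoxy]-2-methoxybenzoic acid
Conditions: Bu4NF (excess), THF, 0 → 40 °C; aq. NH4Cl
Reagents that add atoms: none
Why: Fluoride-driven desilylation under non-acidic conditions frees the benzylic carbinol without ionising the electron-rich benzylic C–O bond, so the (S) configuration should be retained.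

**Compound list**

1 | 4-hydroxy-2-methoxybenzaldehyde | COc1cc(O)ccc1C=O | starting material
2 | 2-methoxy-4-(methoxymethoxy)benzaldehyde | COCOc1ccc(C=O)c(OC)c1 | intermediate
3 | isobutylmagnesium bromide | CC(C)C[Mg]Br | starting material
4 | rac-1-[2-methoxy-4-(methoxymethoxy)phenyl]-3-methylbutan-1-ol | COCOc1ccc(C(O)CC(C)C)c(OC)c1 | intermediate
5 | 1-[2-methoxy-4-(methoxymethoxy)phenyl]-3-methylbutan-1-one | COCOc1ccc(C(=O)CC(C)C)c(OC)c1 | intermediate
6 | (1S)-1-[2-methoxy-4-(methoxymethoxy)phenyl]-3-methylbutan-1-ol | COCOc1ccc([C@@H](O)CC(C)C)c(OC)c1 | intermediate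
7 | tert-butyl{(1S)-1-[2-methoxy-4-(methoxymethoxy)phenyl]-3-methylbutoxy}dimethylsilane | COCOc1ccc([C@@H](O[Si](C)(C)C(C)(C)C)CC(C)C)c(OC)c1 | intermediate
8 | {3-[(1S)-1-(tert-butyldimethylsilyloxy)-3-methylbutyl]-2-methoxy-6-(methoxymethoxy)phenyl}lithium | COCOc1ccc([C@@H](O[Si](C)(C)C(C)(C)C)CC(C)C)c(OC)c1[Li] | intermediate
9 | 3-[(1S)-1-(tert-butyldimethylsilyloxy)-3-methylbutyl]-2-methoxy-6-(methoxymethoxy)benzoic acid | COCOc1ccc([C@@H](O[Si](C)(C)C(C)(C)C)CC(C)C)c(OC)c1C(=O)O | intermediate
10 | propargyl bromide (3-bromoprop-1-yne) | C#CCBr | starting material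
11 | prop-2-yn-1-yl 3-[(1S)-1-(tert-butyldimethylsilyloxy)-3-methylbutyl]-2-methoxy-6-(methoxymethoxy)benzoate | COCOc1ccc([C@@H](O[Si](C)(C)C(C)(C)C)CC(C)C)c(OC)c1C(=O)OCC#C | intermediate
12 | prop-2-yn-1-yl 3-[(1S)-1-(tert-butyldimethylsilyloxy)-3-methylbutyl]-2-methoxy-6-(trimethylsilyloxy)benzoate | C[Si](C)(C)Oc1ccc([C@@H](O[Si](C)(C)C(C)(C)C)CC(C)C)c(OC)c1C(=O)OCC#C | intermediate
13 | prop-2-yn-1-yl 3-[(1S)-1-(tert-butyldimethylsilyloxy)-3-methylbutyl]-6-hydroxy-2-methoxybenzoate | COc1c([C@@H](O[Si](C)(C)C(C)(C)C)CC(C)C)ccc(O)c1C(=O)OCC#C | intermediate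
14 | triacetic acid lactone (4-hydroxy-6-methyl-2H-pyran-2-one) | CC1=CC(O)=CC(=O)O1 | starting material
15 | 3-diazo-6-methyl-2H-pyran-2,4(3H)-dione | CC1=CC(=O)C(=[N+]=[N-])C(=O)O1 | intermediate
16 | prop-2-yn-1-yl 3-[(1S)-1-(tert-butyldimethylsilyloxy)-3-methylbutyl]-6-[(4-hydroxy-6-methyl-2-oxo-2H-pyran-3-yl)oxy]-2-methoxybenzoate | COc1c([C@@H](O[Si](C)(C)C(C)(C)C)CC(C)C)ccc(OC2=C(O)C=C(C)OC2=O)c1C(=O)OCC#C | intermediate
17 | prop-2-yn-1-yl 3-[(1S)-1-(tert-butyldimethylsilyloxy)-3-methylbutyl]-2-methoxy-6-{[6-methyl-2-oxo-4-(pivaloyloxy)-2H-pyran-3-yl]oxy}benzoate | COc1c([C@@H](O[Si](C)(C)C(C)(C)C)CC(C)C)ccc(OC2=C(OC(=O)C(C)(C)C)C=C(C)OC2=O)c1C(=O)OCC#C | intermediate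
18 | Diels–Alder adduct: 1-methyl-5-(pivaloyloxy)-2-oxabicyclo[2.2.2]octa-5,7-dien-3-one whose bridgehead C4 (through the ring A ether oxygen) and C8 (through CH2–O–C(=O)) are spanned by ring A as the eight-membered lactone; (S) at the silyloxy carbon, bridgeheads undefined | COc1c([C@@H](O[Si](C)(C)C(C)(C)C)CC(C)C)ccc2OC34C(=O)OC(C)(C=C3OC(=O)C(C)(C)C)C=C4COC(=O)c12 | intermediate
19 | (S)-3-[1-(tert-butyldimethylsilyloxy)-3-methylbutyl]-4-methoxy-9-methyl-5-oxo-5H,7H-dibenzo[b,g][1,5]dioxocin-11-yl pivalate | COc1c([C@@H](O[Si](C)(C)C(C)(C)C)CC(C)C)ccc2Oc3c(OC(=O)C(C)(C)C)cc(C)cc3COC(=O)c12 | intermediate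
20 | 3-[(1S)-1-(tert-butyldimethylsilyloxy)-3-methylbutyl]-6-[2-hydroxy-6-(hydroxymethyl)-4-methylphenoxy]-2-methoxybenzoic acid | COc1c([C@@H](O[Si](C)(C)C(C)(C)C)CC(C)C)ccc(Oc2c(O)cc(C)cc2CO)c1C(=O)O | intermediate
21 | 3-[(1S)-1-hydroxy-3-methylbutyl]-6-[2-hydroxy-6-(hydroxymethyl)-4-methylphenoxy]-2-methoxybenzoic acid (CNP0221397.1) | COc1c([C@@H](O)CC(C)C)ccc(Oc2c(O)cc(C)cc2CO)c1C(=O)O | target

**Step count and risks**

Total step count: 14. Longest linear sequence: 13 steps (steps 1–8 and 10–14); step 9 is a one-step side branch.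

Steps most likely to fail:

1. Step 12. The alkyne may not reach the pyrone face, because the eight-membered tether ring demands the less stable ester rotamer, so that thermal decomposition or intermolecular cycloaddition could outrun ring closure. The fallback uses known chemistry and brings ring B in ready-made; it sets out from phenol 13 and rejoins the route at 20. SNAr of the phenoxide of 13 (K2CO3, DMF, 90 °C) on 3-(allyloxy)-2-fluoro-5-methylbenzaldehyde F1, itself obtained by O-allylation of 2-fluoro-3-hydroxy-5-methylbenzaldehyde, should give the diaryl ether aldehyde prop-2-yn-1-yl 6-[2-(allyloxy)-6-formyl-4-methylphenoxy]-3-[(1S)-1-(tert-butyldimethylsilyloxy)-3-methylbutyl]-2-methoxybenzoate F2. NaBH4 in MeOH/THF at 0 °C should reduce the formyl group to the C6' hydroxymethyl group of the benzylic alcohol F3. LiOH in aqueous THF should cleave the propargyl ester to the allyl-protected acid F4. Pd(PPh3)4 with morpholine should then remove the allyl ether and give 20.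

2. Step 10. The rhodium carbenoid may be captured by the terminal alkyne (cyclopropenation or furan annulation) or by the arene, in competition with insertion into the hydrogen-bonded phenol O–H. The fallback keeps the alkyne out of the insertion step; it sets out from acid 9 and rejoins at 17. Alkylation of 9 with allyl bromide (K2CO3, DMF) should give allyl 3-[(1S)-1-(tert-butyldimethylsilyloxy)-3-methylbutyl]-2-methoxy-6-(methoxymethoxy)benzoate F5. MOM cleavage as in step 8 should give the allyl ester phenol F6. Insertion with 15 under Rh2(OAc)4 should give the allyl ester hydroxypyrone F7, and pivaloylation as in step 11 its pivalate F8. Pd(PPh3)4 with PhSiH3 should remove the allyl ester to give the pyronyl ether acid F9. Mitsunobu esterification of F9 with propargyl alcohol (PPh3, diisopropyl azodicarboxylate) then installs the alkyne last and gives 17.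

3. Step 8. The silyl triflate may also ionise or desilylate the electron-rich benzylic silyl ether, with loss of the protecting group or of configuration. The fallback moves the unmasking one stage earlier and changes its mechanism; it sets out from acid 9 and rejoins at 13. In 9 the neighbouring carboxyl group can act as an intramolecular general acid on the MOM acetal, so warm aqueous acetic acid in THF should suffice to give 3-[(1S)-1-(tert-butyldimethylsilyloxy)-3-methylbutyl]-6-hydroxy-2-methoxybenzoic acid F10. Selective alkylation of its carboxylate with propargyl bromide 10 and KHCO3 in DMF, under which the hydrogen-bonded phenol stays free, gives 13.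

**Further compounds**

F1 | step 12 | 3-(allyloxy)-2-fluoro-5-methylbenzaldehyde | C=CCOc1cc(C)cc(C=O)c1F
F2 | step 12 | prop-2-yn-1-yl 6-[2-(allyloxy)-6-formyl-4-methylphenoxy]-3-[(1S)-1-(tert-butyldimethylsilyloxy)-3-methylbutyl]-2-methoxybenzoate | COc1c([C@@H](O[Si](C)(C)C(C)(C)C)CC(C)C)ccc(Oc2c(OCC=C)cc(C)cc2C=O)c1C(=O)OCC#C
F3 | step 12 | prop-2-yn-1-yl 6-[2-(allyloxy)-6-(hydroxymethyl)-4-methylphenoxy]-3-[(1S)-1-(tert-butyldimethylsilyloxy)-3-methylbutyl]-2-methoxybenzoate | COc1c([C@@H](O[Si](C)(C)C(C)(C)C)CC(C)C)ccc(Oc2c(OCC=C)cc(C)cc2CO)c1C(=O)OCC#C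
F4 | step 12 | 6-[2-(allyloxy)-6-(hydroxymethyl)-4-methylphenoxy]-3-[(1S)-1-(tert-butyldimethylsilyloxy)-3-methylbutyl]-2-methoxybenzoic acid | COc1c([C@@H](O[Si](C)(C)C(C)(C)C)CC(C)C)ccc(Oc2c(OCC=C)cc(C)cc2CO)c1C(=O)O
F5 | step 10 | allyl 3-[(1S)-1-(tert-butyldimethylsilyloxy)-3-methylbutyl]-2-methoxy-6-(methoxymethoxy)benzoate | COCOc1ccc([C@@H](O[Si](C)(C)C(C)(C)C)CC(C)C)c(OC)c1C(=O)OCC=C
F6 | step 10 | allyl 3-[(1S)-1-(tert-butyldimethylsilyloxy)-3-methylbutyl]-6-hydroxy-2-methoxybenzoate | COc1c([C@@H](O[Si](C)(C)C(C)(C)C)CC(C)C)ccc(O)c1C(=O)OCC=C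
F7 | step 10 | allyl 3-[(1S)-1-(tert-butyldimethylsilyloxy)-3-methylbutyl]-6-[(4-hydroxy-6-methyl-2-oxo-2H-pyran-3-yl)oxy]-2-methoxybenzoate | COc1c([C@@H](O[Si](C)(C)C(C)(C)C)CC(C)C)ccc(OC2=C(O)C=C(C)OC2=O)c1C(=O)OCC=C
F8 | step 10 | allyl 3-[(1S)-1-(tert-butyldimethylsilyloxy)-3-methylbutyl]-2-methoxy-6-{[6-methyl-2-oxo-4-(pivaloyloxy)-2H-pyran-3-yl]oxy}benzoate | COc1c([C@@H](O[Si](C)(C)C(C)(C)C)CC(C)C)ccc(OC2=C(OC(=O)C(C)(C)C)C=C(C)OC2=O)c1C(=O)OCC=C
F9 | step 10 | 3-[(1S)-1-(tert-butyldimethylsilyloxy)-3-methylbutyl]-2-methoxy-6-{[6-methyl-2-oxo-4-(pivaloyloxy)-2H-pyran-3-yl]oxy}benzoic acid | COc1c([C@@H](O[Si](C)(C)C(C)(C)C)CC(C)C)ccc(OC2=C(OC(=O)C(C)(C)C)C=C(C)OC2=O)c1C(=O)O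
F10 | step 8 | 3-[(1S)-1-(tert-butyldimethylsilyloxy)-3-methylbutyl]-6-hydroxy-2-methoxybenzoic acid | COc1c([C@@H](O[Si](C)(C)C(C)(C)C)CC(C)C)ccc(O)c1C(=O)O
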